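**Retrosynthetic overview**
- The target comes from a (2S)-6-(1,1-dimethylallyl)-5-hydroxyflavanone by C3 hydroxylation trans to the aryl group (flavanone 3-hydroxylase-like) and MOM removal.
- That flavanone comes from a (2S)-5-O-prenyl flavanone by aromatic Claisen rearrangement; C6 is the only free ortho position, so the prenyl unit arrives there as the 1,1-dimethylallyl group.
- The 5-O-prenyl flavanone comes from a 2'-hydroxy-6'-prenyloxychalcone by enantioselective 6-endo oxa-Michael closure (chalcone isomerase-like); there is only one free OH, so only one regioisomer can form, and C2 is set here.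
- The chalcone comes from a Claisen–Schmidt condensation of 4-O-MOM-6-O-prenyl-phloracetophenone with 4-(methoxymethoxy)benzaldehyde.
- Ring order: rings A and B are bought as arenes; ring C is the only ring made (step 4) and is then decorated at C6 and C3.

Assumption: 4-(methoxymethoxy)benzaldehyde is bought as such, commercial 2,4,6-trihydroxyacetophenone monohydrate is dried before use, and the sense of induction of the step 4 catalyst is assigned by analogy (if it proves opposite, the quinine-derived pseudoenantiomer replaces it).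

**Step 1**
Reactants: 1 2,4,6-trihydroxyacetophenone
Product: 2 1-[2,6-dihydroxy-4-(methoxymethoxy)phenyl]ethanone
Conditions: MOMCl (1.0 equiv), i-Pr2NEt (1.2 equiv), THF, −10 → 0 °C
Reagents that add atoms: chloromethyl methyl ether (MOMCl), COCCl
Why: Williamson-type O-alkylation (MOM protection); the 4-OH, para to the acetyl group and not chelated, is the most acidic and least hindered phenol, so one equivalent of MOMCl caps it first while the ortho hydroxyls are held back by hydrogen bonding to the ketone (some 4,6-bis-MOM ether is separated).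

**Step 2**
Reactants: 2 1-[2,6-dihydroxy-4-(methoxymethoxy)phenyl]ethanone; 3 1-bromo-3-methylbut-2-ene (prenyl bromide)
Product: 4 1-[2-hydroxy-4-(methoxymethoxy)-6-(3-methylbut-2-en-1-yloxy)phenyl]ethanone
Conditions: K2CO3 (1.5 equiv), acetone, reflux
Reagents that add atoms: none
Why: Williamson ether synthesis; the two ortho hydroxyls of 2 are equivalent, and after the first O-prenylation the remaining one is locked in a chelate with the ketone and resists a second alkylation.

**Step 3**
Reactants: 4 1-[2-hydroxy-4-(methoxymethoxy)-6-(3-methylbut-2-en-1-yloxy)phenyl]ethanone; 5 4-(methoxymethoxy)benzaldehyde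
Product: 7 (E)-1-[2-hydroxy-4-(methoxymethoxy)-6-(3-methylbut-2-en-1-yloxy)phenyl]-3-[4-(methoxymethoxy)phenyl]prop-2-en-1-one, via aldol adduct 6 (not isolated)
Conditions: KOH (50% aq., excess), EtOH, rt, 36 h; then cold aq. NH4Cl to pH 6
Reagents that add atoms: none
Why: Claisen–Schmidt (crossed aldol) condensation; the enolate of 4 adds to the non-enolisable aldehyde and aldol 6 dehydrates by E1cB to the conjugated (E)-enone, which in strong base is held as its phenoxide and does not cyclise.

**Step 4**
Reactants: 7 (E)-1-[2-hydroxy-4-(methoxymethoxy)-6-(3-methylbut-2-en-1-yloxy)phenyl]-3-[4-(methoxymethoxy)phenyl]prop-2-en-1-one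
Product: 8 (2S)-7-(methoxymethoxy)-2-[4-(methoxymethoxy)phenyl]-5-(3-methylbut-2-en-1-yloxy)chroman-4-one
Conditions: N-[3,5-bis(trifluoromethyl)phenyl]-N'-(9-deoxy-9-epi-quinidin-9-yl)squaramide (10 mol %), toluene, 4 Å MS, 0 °C, 48–72 h; filter through silica, recrystallise
Reagents that add atoms: none
Why: Proposed new method: enantioselective 6-endo-trig intramolecular oxa-Michael addition of an unactivated 2'-hydroxychalcone, in which the quinuclidine nitrogen ion-pairs with the acidic 2'-OH while the squaramide NH groups bind the enone carbonyl, break the internal OH···O=C chelate and present one enantioface of the s-cis enone to the phenoxide, and the enolate is then protonated by the quinuclidinium to give the (2S) centre; the 6'-prenyloxy group twists the aroyl unit out of conjugation so ring closure is downhill and the racemising retro-addition is slow at 0 °C; the closest known reaction type is the bifunctional cinchona amine–thiourea-catalysed oxa-Michael cyclisation of α-alkoxycarbonyl-activated 2'-hydroxychalcones, and the enzymatic model is chalcone isomerase.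

**Step 5**
Reactants: 8 (2S)-7-(methoxymethoxy)-2-[4-(methoxymethoxy)phenyl]-5-(3-methylbut-2-en-1-yloxy)chroman-4-one
Product: 10 (2S)-5-hydroxy-7-(methoxymethoxy)-2-[4-(methoxymethoxy)phenyl]-6-(2-methylbut-3-en-2-yl)chroman-4-one, via ortho-dienone 9 (not isolated)
Conditions: Eu(fod)3 [fod = 6,6,7,7,8,8,8-heptafluoro-2,2-dimethyloctane-3,5-dionate] (10 mol %), acid-free CHCl3, 50 °C
Reagents that add atoms: none
Why: Aromatic Claisen rearrangement ([3,3]-sigmatropic) accelerated by the oxophilic trivalent europium centre chelated between the C4 carbonyl and the 5-ether oxygen; C6 is the only free ortho position, the allyl unit is inverted to the 1,1-dimethylallyl group, tautomerisation of dienone 9 at this low temperature is expected to outrun the Cope shift to C8, and C2 is untouched.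

**Step 6**
Reactants: 10 (2S)-5-hydroxy-7-(methoxymethoxy)-2-[4-(methoxymethoxy)phenyl]-6-(2-methylbut-3-en-2-yl)chroman-4-one
Product: 14 (2R,3R)-3,5,7-trihydroxy-2-(4-hydroxyphenyl)-6-(2-methylbut-3-en-2-yl)chroman-4-one, via bis-silyl enol ether 11 (not isolated), via silyloxy epoxide 12 (not isolated), via bis-MOM dihydroflavonol 13 (not isolated)
Conditions: TMSOTf (3 equiv), Et3N (4 equiv), CH2Cl2, 0 °C; evaporate, pentane, filter; DMDO (1.1 equiv), acetone/CH2Cl2, −40 → 0 °C; then 1.5 M HCl, MeOH, 40 °C
Reagents that add atoms: dimethyldioxirane (DMDO), CC1(C)OO1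
Why: Rubottom oxidation followed by acid methanolysis; soft enolisation avoids a free enolate (no retro-oxa-Michael ring opening, so C2 is kept), DMDO epoxidises the electron-rich C3=C4 bond of 11 on the face opposite the C2 aryl group to set the 2,3-trans (3R) centre while the hindered monosubstituted vinyl group reacts far more slowly, and HCl/MeOH opens silyloxy epoxide 12 to the ketol and removes both silyl and both MOM groups (any MOM/TMS exchange caused by TMSOTf ends at the same product).

**Compound list**
1 | 1-(2,4,6-trihydroxyphenyl)ethanone (2,4,6-trihydroxyacetophenone) | CC(=O)c1c(O)cc(O)cc1O | starting material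
2 | 1-[2,6-dihydroxy-4-(methoxymethoxy)phenyl]ethanone | CC(=O)c1c(O)cc(OCOC)cc1O | intermediate
3 | 1-bromo-3-methylbut-2-ene (prenyl bromide) | CC(C)=CCBr | starting material
4 | 1-[2-hydroxy-4-(methoxymethoxy)-6-(3-methylbut-2-en-1-yloxy)phenyl]ethanone | CC(=O)c1c(O)cc(OCOC)cc1OCC=C(C)C | intermediate
5 | 4-(methoxymethoxy)benzaldehyde | COCOc1ccc(C=O)cc1 | starting material
6 | aldol adduct (racemic, not isolated): 3-hydroxy-1-[2-hydroxy-4-(methoxymethoxy)-6-(3-methylbut-2-en-1-yloxy)phenyl]-3-[4-(methoxymethoxy)phenyl]propan-1-one | COCOc1ccc(C(O)CC(=O)c2c(O)cc(OCOC)cc2OCC=C(C)C)cc1 | intermediate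
7 | (E)-1-[2-hydroxy-4-(methoxymethoxy)-6-(3-methylbut-2-en-1-yloxy)phenyl]-3-[4-(methoxymethoxy)phenyl]prop-2-en-1-one (chalcone) | COCOc1ccc(/C=C/C(=O)c2c(O)cc(OCOC)cc2OCC=C(C)C)cc1 | intermediate
8 | (2S)-7-(methoxymethoxy)-2-[4-(methoxymethoxy)phenyl]-5-(3-methylbut-2-en-1-yloxy)chroman-4-one | CC(C)=CCOc1cc(OCOC)cc2c1C(=O)C[C@@H](c3ccc(OCOC)cc3)O2 | intermediate
9 | ortho-dienone (not isolated, both C6 epimers): (2S)-7-(methoxymethoxy)-2-[4-(methoxymethoxy)phenyl]-6-(2-methylbut-3-en-2-yl)-2,3-dihydro-4H-chromene-4,5(6H)-dione | C=CC(C)(C)C1C(OCOC)=CC2=C(C1=O)C(=O)C[C@@H](c3ccc(OCOC)cc3)O2 | intermediate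
10 | (2S)-5-hydroxy-7-(methoxymethoxy)-2-[4-(methoxymethoxy)phenyl]-6-(2-methylbut-3-en-2-yl)chroman-4-one | C=CC(C)(C)c1c(OCOC)cc2c(c1O)C(=O)C[C@@H](c3ccc(OCOC)cc3)O2 | intermediate
11 | bis-silyl enol ether (not isolated): (2S)-7-(methoxymethoxy)-2-[4-(methoxymethoxy)phenyl]-6-(2-methylbut-3-en-2-yl)-4,5-bis(trimethylsilyloxy)-2H-chromene | C=CC(C)(C)c1c(OCOC)cc2c(c1O[Si](C)(C)C)C(O[Si](C)(C)C)=C[C@@H](c3ccc(OCOC)cc3)O2 | intermediate
12 | silyloxy epoxide (not isolated): 3,4-epoxide of 11, oxirane oxygen on the face opposite the C2 aryl group, C4 carrying OSiMe3 | C=CC(C)(C)c1c(OCOC)cc2c(c1O[Si](C)(C)C)[C@]4(O[Si](C)(C)C)O[C@@H]4[C@@H](c3ccc(OCOC)cc3)O2 | intermediate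
13 | bis-MOM dihydroflavonol (not isolated): (2R,3R)-3,5-dihydroxy-7-(methoxymethoxy)-2-[4-(methoxymethoxy)phenyl]-6-(2-methylbut-3-en-2-yl)chroman-4-one | C=CC(C)(C)c1c(OCOC)cc2c(c1O)C(=O)[C@H](O)[C@@H](c3ccc(OCOC)cc3)O2 | intermediate
14 | (2R,3R)-3,5,7-trihydroxy-2-(4-hydroxyphenyl)-6-(2-methylbut-3-en-2-yl)chroman-4-one (CNP0527000.1) | C=CC(C)(C)c1c(O)cc2c(c1O)C(=O)[C@H](O)[C@@H](c1ccc(O)cc1)O2 | target

**Totals**
Total step count: 6. Longest linear sequence: 6 steps (1 → 2 → 4 → 7 → 8 → 10 → 14).

**Three steps most likely to fail**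

Step 4 (enantioselective ring closure). The oxa-Michael addition is reversible and unactivated chalcones have given only modest ee with related catalysts. The fallback is racemic closure followed by kinetic resolution. It sets out from chalcone 7: NaOAc in refluxing EtOH closes the ring without stereocontrol to the racemic flavanone F1. Asymmetric transfer hydrogenation with RuCl(p-cymene)[(R,R)-TsDPEN] and HCO2H/Et3N in EtOAc at rt, stopped near 55% conversion, reduces the matched (2R) enantiomer to the (2R,4R)-cis-flavan-4-ol F2. The unreacted (2S) ketone is compound 8, where the route is rejoined. F2 can be oxidised back with Dess–Martin periodinane and re-racemised with NaOAc to F1. The same resolution also polishes scalemic 8 from step 4.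

Step 5 (Claisen rearrangement). Dienone 9 may undergo the Cope shift to the 8-prenyl isomer before it tautomerises, and the Lewis acid may erode ee or cyclise the product onto the 5-OH. The fallback forms the aryl–C(Me)2 bond by cross-coupling instead of a sigmatropic shift. It sets out from 2: Claisen–Schmidt condensation of 2 with 5 (KOH, EtOH) gives the symmetric 2',6'-dihydroxychalcone F3. Ring closure under the step 4 conditions gives the (2S)-5-hydroxyflavanone F4; either hydroxyl gives the same product. Iodination with BnMe3N·ICl2 and CaCO3 in CH2Cl2/MeOH goes ortho to the chelated 5-OH and gives the 6-iodoflavanone F5. Suzuki–Miyaura coupling of F5 with prenylboronic acid pinacol ester (Pd(OAc)2, a γ-directing biaryl dialkylphosphine, K3PO4, THF/H2O, 40 °C) transposes the allyl unit and gives the 1,1-dimethylallyl arene, which is compound 10.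

Step 6 (Rubottom oxidation and deprotection). Risks are over-oxidation by DMDO, a cis/trans mixture at C3, and acid-induced addition of a phenol to the dimethylallyl vinyl group. The fallback brings in the C3 oxygen before ring closure by enantioselective chalcone epoxidation. It sets out from 7: NaH and MOMCl in DMF cap the 2'-OH to give the fully MOM-protected chalcone F6. Juliá–Colonna epoxidation (poly-L-leucine, urea–H2O2, DBU, THF) gives the (2R,3S)-epoxyketone F7. HCl in MeOH at 45 °C removes the MOM groups, and the freed 2'-OH opens the oxirane at the benzylic carbon with inversion (6-endo) to give the (2R,3R)-5-O-prenyl dihydroflavonol F8. Claisen rearrangement of F8 with Eu(fod)3 in CHCl3 at 50 °C then gives the target 14 directly.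

**Further compounds**
F1 | step 4 | racemic 7-(methoxymethoxy)-2-[4-(methoxymethoxy)phenyl]-5-(3-methylbut-2-en-1-yloxy)chroman-4-one | CC(C)=CCOc1cc(OCOC)cc2c1C(=O)CC(c3ccc(OCOC)cc3)O2
F2 | step 4 | (2R,4R)-7-(methoxymethoxy)-2-[4-(methoxymethoxy)phenyl]-5-(3-methylbut-2-en-1-yloxy)chroman-4-ol | CC(C)=CCOc1cc(OCOC)cc2c1[C@H](O)C[C@H](c3ccc(OCOC)cc3)O2
F3 | step 5 | (E)-1-[2,6-dihydroxy-4-(methoxymethoxy)phenyl]-3-[4-(methoxymethoxy)phenyl]prop-2-en-1-one | COCOc1ccc(/C=C/C(=O)c2c(O)cc(OCOC)cc2O)cc1
F4 | step 5 | (2S)-5-hydroxy-7-(methoxymethoxy)-2-[4-(methoxymethoxy)phenyl]chroman-4-one | Oc1cc(OCOC)cc2c1C(=O)C[C@@H](c3ccc(OCOC)cc3)O2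
F5 | step 5 | (2S)-5-hydroxy-6-iodo-7-(methoxymethoxy)-2-[4-(methoxymethoxy)phenyl]chroman-4-one | Ic1c(OCOC)cc2c(c1O)C(=O)C[C@@H](c3ccc(OCOC)cc3)O2
F6 | step 6 | (E)-1-[2,4-bis(methoxymethoxy)-6-(3-methylbut-2-en-1-yloxy)phenyl]-3-[4-(methoxymethoxy)phenyl]prop-2-en-1-one | COCOc1ccc(/C=C/C(=O)c2c(OCOC)cc(OCOC)cc2OCC=C(C)C)cc1
F7 | step 6 | [2,4-bis(methoxymethoxy)-6-(3-methylbut-2-en-1-yloxy)phenyl][(2R,3S)-3-[4-(methoxymethoxy)phenyl]oxiran-2-yl]methanone | O=C(c1c(OCOC)cc(OCOC)cc1OCC=C(C)C)[C@@H]2O[C@H]2c3ccc(OCOC)cc3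
F8 | step 6 | (2R,3R)-3,7-dihydroxy-2-(4-hydroxyphenyl)-5-(3-methylbut-2-en-1-yloxy)chroman-4-one | CC(C)=CCOc1cc(O)cc2c1C(=O)[C@H](O)[C@@H](c3ccc(O)cc3)O2
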